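The readings were computed from invented constants.

The easy step comes first. I turn one reading of target in each earlier run, a fraction y at time t, into an apparent first-order constant k = −ln(1−y)/t, and I compare elm with ash at the same time.

the same everywhere: starting material 0.050 M

|  | second substrate | partner | free catalyst | remark |
|---|---|---|---|---|
| elm | 0.50 equiv | 1.8 equiv | 3 mol% | run made earlier |
| ash | 0.50 equiv | 1.8 equiv | 6.8 mol% | run made earlier |
| flask | 0.500 equiv | 1.80 equiv | 4.5 mol% |  |

- elm (time / min: target / %): 0.417: 20.5; 0.667: 29.7; 1.00: 40.3; 2.00: 63.7; 3.00: 72.3; 5.00: 86.1
- ash (time / min: target / %): 0.417: 41.3; 0.667: 55.9; 1.00: 73.0; 2.00: 90.8; 3.00: 96.3; 5.00: 99.8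

(each reading ± 1 percentage point)

- apparent order in free catalyst when 10% of the starting material are converted (percent change of the rate of making target for one percent more free catalyst charged)

- what was read earlier has a scatter of 1 percentage point, one standard deviation
- what is bound to the catalyst counts as converted

Before taking a number, I ask which inputs matter. The concentration and the equivalents are alike in both runs, so they do not separate the two k. The loadings enter once, as the divisor 0.818, the logarithm of their ratio. Among the readings, a point on elm's first reading moves the result 1.71 times as far as a point on ash's first reading. Ash's reading at 3.00 min weighs 2.56 times as much as its first, so late readings are poor witnesses.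

I therefore define n as the logarithm of the ratio of the two k over the logarithm of the ratio of the loadings. The first readings give 1.03, and this two-run order is what I carry. The next pair gives 1.03, while the pair at 3.00 min gives 1.15, which I set aside. The flask's loading of 4.5 mol% lies between the two runs, so I commit to n for it.

The forecast says 1.05, within 0.88 to 1.22, noting that “Scaling time by catalyst loading nearly overlays the early points”. The flask gives 1.0.

    starting material + free catalyst ⇌ catalyst intermediate A (K = 5200 L mol⁻¹, k = 24.0 L mol⁻¹ s⁻¹)
    partner + catalyst intermediate A → free catalyst + target (k = 7.20 L mol⁻¹ s⁻¹)
    second substrate + free catalyst ⇌ catalyst intermediate B (K = 41.0 L mol⁻¹, k = 63.0 L mol⁻¹ s⁻¹)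
    partner + catalyst intermediate B → free catalyst + second product (k = 1.40 L mol⁻¹ s⁻¹)
    partner + free catalyst → spent catalyst (k = 0.0390 L mol⁻¹ s⁻¹)
    free catalyst ⇌ dormant form (K = 8.20, k = 0.0140 s⁻¹)

Elm's first reading gives k = 0.550 min⁻¹. Scaled with n to this flask's loading and applied to the starting material left at 10% conversion, it gives 0.0376 M min⁻¹, and this flask shows 0.0384 M min⁻¹ at 0.109 min. Of the changes tried on this flask, the largest single effect on that rate comes from the reverse step, catalyst intermediate B back to second substrate and free catalyst: without that step, the rate stands at 0.266 times the actual one.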